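**Retrosynthetic overview**
1. The target is a central 3-bromocatechol (ring B: C1-OH, C2-OH, C3-Br, C6-H). Its adjacent carbons C4 and C5 carry the same 2,3-dibromo-4,5-dihydroxybenzyl group (ring C on C4, ring A on C5). The last disconnection is the cleavage of all ether bonds (four OMe, one O-CH2-O) in one BBr3 operation.
2. The key disconnection cuts both ArCH2–C(ring B) bonds at once. It is a three-component double Friedel–Crafts benzylation of 4-bromo-1,3-benzodioxole with two molecules of (2,3-dibromo-4,5-dimethoxyphenyl)methanol. Its closing event bonds the CH2 of ring C to the ring-B carbon between C–Br and C–CH2(ring A).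
3. Enabling feature: ring-B C4 is para to the oxygen on C1 and C5 is para to the oxygen on C2, and rings A and C with their CH2 groups are identical. In each benzyl unit the carbon para to the 5-oxygen is blocked by Br, so the electrophile cannot oligomerise. The temporary dioxole ring keeps both ring-B oxygens conjugated and leaves C6-H, an α-position of the benzodioxole, as the least reactive site.
4. The electrophile comes from vanillin by dibromination, O-methylation and reduction, so all five bromines are in place before the union.
5. Ring order: no carbocycle is built, since all three benzene rings are bought. The only extra ring, the dioxole on ring B, is present from the start and is opened in the last step.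

Key step: step 4

Remark: the target has no stereocentre and no configurationally stable axis is expected, so no SMILES carries a stereodescriptor. Vanillin and 4-bromo-1,3-benzodioxole are taken as commercial.

**Step 1**
Reactants: 1 vanillin (4-hydroxy-3-methoxybenzaldehyde)
Product: 2 2,3-dibromo-4-hydroxy-5-methoxybenzaldehyde (5,6-dibromovanillin)
Conditions: Br2 (2.3 equiv), Fe powder (cat.), AcOH, rt → 60 °C
Reagents that add atoms: bromine, BrBr
Why: In this electrophilic aromatic bromination the free 4-OH places the first bromine at C5 (ortho) and the 3-OMe directs the slower, iron-assisted second bromination to C6 (para to OMe), which should give the dibromo pattern of rings A and C.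

**Step 2**
Reactants: 2 2,3-dibromo-4-hydroxy-5-methoxybenzaldehyde
Product: 3 2,3-dibromo-4,5-dimethoxybenzaldehyde
Conditions: MeI, K2CO3, DMF, rt
Reagents that add atoms: iodomethane, CI
Why: Williamson ether synthesis on the acidic, bromine-flanked phenol should be clean because the aldehyde and the aryl bromides are inert to MeI/K2CO3, and it masks the OH before the acid-catalysed key step.

**Step 3**
Reactants: 3 2,3-dibromo-4,5-dimethoxybenzaldehyde
Product: 4 (2,3-dibromo-4,5-dimethoxyphenyl)methanol
Conditions: NaBH4, MeOH/THF, 0 °C
Reagents that add atoms: none
Why: Borohydride reduction of an aromatic aldehyde is chemoselective, leaves aryl bromides and methyl ethers untouched and creates no stereocentre.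

**Step 4**
Reactants: 4 (2,3-dibromo-4,5-dimethoxyphenyl)methanol (two molecules), 5 4-bromo-1,3-benzodioxole
Product: 7 4-bromo-5,6-bis(2,3-dibromo-4,5-dimethoxybenzyl)-1,3-benzodioxole, via mono-benzylated bromobenzodioxole 6 (not isolated)
Conditions: TfOH (10 mol %), HFIP, 40 °C, Ar; 4 (2.2 equiv) added slowly
Reagents that add atoms: none
Why: This is an acid-catalysed dehydrative Friedel–Crafts benzylation run twice in one flask (three components, two C–C bonds): TfOH in strongly ionising HFIP converts 4 into the 2,3-dibromo-4,5-dimethoxybenzyl cation, which attacks 5 at the open C6 (para to O3) to give 6, and a second cation then attacks 6 at C5, the carbon between C4–Br and C6–CH2Ar and para to O1, with loss of a proton each time. The closest known reaction types are the acid- or AlCl3-mediated benzylation of substituted arenes by bromodimethoxybenzyl alcohols and the 4,5-dialkylation of catechol ethers in cyclotriveratrylene-type condensations, where attack para to oxygen and ortho to a benzyl group is the rule. No ring is closed and no stereocentre is created. The step needs site selectivity on ring B (C5 and C6 over C7), and the fused dioxole secures it by holding both oxygen lone pairs in conjugation even next to bromine, so both para positions stay activated while C7 is the poorly reactive α-position of a 1,3-benzodioxole. Because both incoming groups are the same, the order in which C5 and C6 are filled does not matter and both orders converge on 7. Self-condensation of 4 and further benzylation of rings A and C should be held back because their para-to-methoxy carbon carries bromine, their only free C–H sits on a doubly brominated ring, and slow addition keeps the cation concentration low.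

**Step 5**
Reactants: 7 4-bromo-5,6-bis(2,3-dibromo-4,5-dimethoxybenzyl)-1,3-benzodioxole
Product: 8 3-bromo-4,5-bis(2,3-dibromo-4,5-dihydroxybenzyl)benzene-1,2-diol (target)
Conditions: BBr3 (10 equiv), CH2Cl2, −78 °C → rt; then ice–water
Reagents that add atoms: none
Why: Boron tribromide ether cleavage, the standard last step for polybrominated diarylmethane catechol ethers, should cleave the four aryl methyl ethers and open the dioxole in the same operation, while the aryl bromides and the two diarylmethane CH2 groups are inert at or below room temperature.

**Compound list**
1 | vanillin (4-hydroxy-3-methoxybenzaldehyde) | COc1cc(C=O)ccc1O | starting material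
2 | 2,3-dibromo-4-hydroxy-5-methoxybenzaldehyde | COc1cc(C=O)c(Br)c(Br)c1O | intermediate
3 | 2,3-dibromo-4,5-dimethoxybenzaldehyde | COc1cc(C=O)c(Br)c(Br)c1OC | intermediate
4 | (2,3-dibromo-4,5-dimethoxyphenyl)methanol | COc1cc(CO)c(Br)c(Br)c1OC | intermediate
5 | 4-bromo-1,3-benzodioxole | Brc1cccc2OCOc12 | starting material
6 | 4-bromo-6-(2,3-dibromo-4,5-dimethoxybenzyl)-1,3-benzodioxole | COc1cc(Cc2cc(Br)c3OCOc3c2)c(Br)c(Br)c1OC | intermediate
7 | 4-bromo-5,6-bis(2,3-dibromo-4,5-dimethoxybenzyl)-1,3-benzodioxole | COc1cc(Cc2cc3OCOc3c(Br)c2Cc2cc(OC)c(OC)c(Br)c2Br)c(Br)c(Br)c1OC | intermediate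
8 | 3-bromo-4,5-bis(2,3-dibromo-4,5-dihydroxybenzyl)benzene-1,2-diol | Oc1cc(Cc2cc(O)c(O)c(Br)c2Cc2cc(O)c(O)c(Br)c2Br)c(Br)c(Br)c1O | target

Total step count: 5. Longest linear sequence: 5 (1 → 2 → 3 → 4 → 7 → 8).

**Steps most likely to fail**

Step 4 is most at risk.
- **What may go wrong:** The second benzylation must enter the crowded ring-B carbon between bromine and the first benzyl group. It may stall at the mono-benzyl stage, drift to the α-position next to the dioxole oxygen, or be undone by acid-induced debenzylation.
- **Fallback:** It reverses the polarity and uses the aldehyde oxidation level. It sets out from 6, isolated from a run with one equivalent of 4.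
  - Iodination with NIS/TFA in MeCN should give 4-bromo-5-iodo-6-(2,3-dibromo-4,5-dimethoxybenzyl)-1,3-benzodioxole F1. Its substitution pattern can be secured before the second large fragment is committed.
  - Iodine–magnesium exchange with iPrMgCl·LiCl in THF at −40 °C should give the arylmagnesium chloride F2. The iodide exchanges faster than the bromides, and the temperature is low enough to avoid aryne formation.
  - Addition of F2 to aldehyde 3 should give the racemic diarylmethanol F3.
  - Ionic hydrogenation with Et3SiH/TFA in CH2Cl2 at 0 °C removes the hydroxyl group and the stereocentre, and the route is rejoined at 7.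

Step 5 is second.
- **What may go wrong:** The methylene carbon of the dioxole leaves as an electrophilic C1 species that may re-alkylate the freed catechol rings. Prolonged contact with BBr3/HBr may cause loss or migration of a benzyl group. The hindered methyl ethers may cleave incompletely, and the product may oxidise in air during work-up.
- **Fallback:** It removes all protecting groups at the monomer stage and makes the union without them.
  - From 3, BBr3 in CH2Cl2 should give 2,3-dibromo-4,5-dihydroxybenzaldehyde F4.
  - NaBH4 in EtOH should then give 2,3-dibromo-4,5-dihydroxybenzyl alcohol F5.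
  - From 5, BCl3 in CH2Cl2 should give 3-bromocatechol F6.
  - Two equivalents of F5 and one of F6 are combined with catalytic TFA in HFIP at rt under argon. Ionisation is assisted by the free para-hydroxyl group. The reaction should pass through 3-bromo-5-(2,3-dibromo-4,5-dihydroxybenzyl)benzene-1,2-diol F7 and rejoin the route directly at 8.

Step 1 is third.
- **What may go wrong:** The second bromination is slow on a deactivated ring and may suffer from poor positional selectivity or from displacement of the formyl group by bromine.
- **Fallback:** It reverses the order of the two brominations by switching the directing group. It sets out from 1.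
  - Ac2O/pyridine should give vanillin acetate F8.
  - In F8 the methoxy group is the strongest director, so Br2/KBr in water should place bromine para to it and give 4-acetoxy-2-bromo-5-methoxybenzaldehyde F9.
  - Hydrolysis with aqueous HCl should give 2-bromo-4-hydroxy-5-methoxybenzaldehyde F10.
  - The easy bromination ortho to the free hydroxyl group (Br2, AcOH, rt) rejoins the route at 2.

**Further compounds**
F1 | step 4 | 4-bromo-5-iodo-6-(2,3-dibromo-4,5-dimethoxybenzyl)-1,3-benzodioxole | COc1cc(Cc2cc3OCOc3c(Br)c2I)c(Br)c(Br)c1OC
F2 | step 4 | [4-bromo-6-(2,3-dibromo-4,5-dimethoxybenzyl)-1,3-benzodioxol-5-yl]magnesium chloride | COc1cc(Cc2cc3OCOc3c(Br)c2[Mg]Cl)c(Br)c(Br)c1OC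
F3 | step 4 | [4-bromo-6-(2,3-dibromo-4,5-dimethoxybenzyl)-1,3-benzodioxol-5-yl](2,3-dibromo-4,5-dimethoxyphenyl)methanol, racemic | COc1cc(Cc2cc3OCOc3c(Br)c2C(O)c2cc(OC)c(OC)c(Br)c2Br)c(Br)c(Br)c1OC
F4 | step 5 | 2,3-dibromo-4,5-dihydroxybenzaldehyde | O=Cc1cc(O)c(O)c(Br)c1Br
F5 | step 5 | 2,3-dibromo-4,5-dihydroxybenzyl alcohol | OCc1cc(O)c(O)c(Br)c1Br
F6 | step 5 | 3-bromocatechol (3-bromobenzene-1,2-diol) | Oc1cccc(Br)c1O
F7 | step 5 | 3-bromo-5-(2,3-dibromo-4,5-dihydroxybenzyl)benzene-1,2-diol | Oc1cc(Cc2cc(O)c(O)c(Br)c2)c(Br)c(Br)c1O
F8 | step 1 | vanillin acetate (4-formyl-2-methoxyphenyl acetate) | COc1cc(C=O)ccc1OC(C)=O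
F9 | step 1 | 4-acetoxy-2-bromo-5-methoxybenzaldehyde | COc1cc(C=O)c(Br)cc1OC(C)=O
F10 | step 1 | 2-bromo-4-hydroxy-5-methoxybenzaldehyde | COc1cc(C=O)c(Br)cc1O
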